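Acredinone A is treated as a pseudo-dimer: ring A with its 2,6-dimethoxybenzoyl group and ring B with C3 and its 2,6-dimethoxyphenyl group both come from one 3-arylphthalide. Everything rests on disconnecting the C1–C2 acyl–vinyl bond of the indenone. In the last step the five-membered ring C1–C2–C3–C3a–C7a is formed by acid-mediated contraction of a six-membered δ-lactone (a 3,4-diaryl-3,4-dihydroisocoumarin) whose ring oxygen sits between C1 and C2: the lactone opens to a stilbene carboxylic acid and its acylium ion at C1 acylates C2 with loss of water. This exploits that both aryl groups on C2=C3 have no free ortho position, so only C2 can be attacked.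

Key step: step 8

Remark on labels: C1 (C=O), C2, C3, C3a and C7a are the indenone atoms of the target and are used for the same atoms in the precursors. Ring B is the benzo ring of the indenone, ring A the benzophenone ring on C2.

Assumption: compounds with stereocenters are carried as racemates or diastereomer mixtures, since the target has no stereocenter and step 8 erases both stereocenters of the lactone.

Step 1
Reactants: 1 4-methoxy-3-methylphenol
Product: 2 1-methoxy-4-(methoxymethoxy)-2-methylbenzene
Conditions: NaH, MOMCl, DMF, 0 °C → rt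
Reagents that add atoms: chloromethyl methyl ether, COCCl
Why: Williamson-type O-alkylation of the sodium phenoxide with the reactive α-chloro ether should give the MOM ether cleanly, which protects the phenol and is the directing group for step 2.

Step 2
Reactants: 2 1-methoxy-4-(methoxymethoxy)-2-methylbenzene; 3 2,6-dimethoxybenzaldehyde
Product: 5 racemic (2,6-dimethoxyphenyl)[5-methoxy-2-(methoxymethoxy)-4-methylphenyl]methanol, via aryllithium 4 (not isolated)
Conditions: n-BuLi, TMEDA, THF, 0 °C; then 3, −78 °C → rt; then H2O
Reagents that add atoms: none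
Why: Directed ortho-metalation: the MOM ether (a stronger director than OMe) steers n-BuLi to its unhindered ortho position rather than the one flanked by the methyl group, and the aryllithium adds to the aldehyde to give the secondary alcohol as a racemate, whose stereocenter is removed later.

Step 3
Reactants: 5 racemic (2,6-dimethoxyphenyl)[5-methoxy-2-(methoxymethoxy)-4-methylphenyl]methanol
Product: 8 racemic 3-(2,6-dimethoxyphenyl)-7-methoxy-4-(methoxymethoxy)-6-methyl-2-benzofuran-1(3H)-one, via dilithio species 6 (not isolated), via hydroxy acid 7 (not isolated)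
Conditions: n-BuLi (2.5 equiv), TMEDA, Et2O–hexane, 0 °C → rt; CO2, −78 °C; then 1 M HCl, rt
Reagents that add atoms: carbon dioxide, O=C=O
Why: Directed ortho-metalation of the lithium alkoxide: the benzylic O–Li and the methoxy group flank the only ring hydrogen ortho to the carbinol carbon (both ortho positions of the dimethoxyphenyl ring are blocked), so lithiation should occur there, and carboxylation followed by spontaneous acid-induced lactonization of the γ-hydroxy acid gives the phthalide.

Step 4
Reactants: 8 racemic 3-(2,6-dimethoxyphenyl)-7-methoxy-4-(methoxymethoxy)-6-methyl-2-benzofuran-1(3H)-one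
Product: 9 2-[(2,6-dimethoxyphenyl)methyl]-6-methoxy-3-(methoxymethoxy)-5-methylbenzoic acid
Conditions: H2 (3 atm), Pd/C (10 wt % Pd), EtOAc–EtOH, 40 °C
Reagents that add atoms: none
Why: Catalytic hydrogenolysis of the doubly benzylic C–O bond of a 3-arylphthalide (a cyclic benzhydryl ester) is a known way to 2-benzylbenzoic acids and leaves the aryl ethers and the MOM group untouched; the stereocenter is removed.

Step 5
Reactants: 8 racemic 3-(2,6-dimethoxyphenyl)-7-methoxy-4-(methoxymethoxy)-6-methyl-2-benzofuran-1(3H)-one
Product: 10 racemic (2,6-dimethoxyphenyl)[2-(hydroxymethyl)-3-methoxy-6-(methoxymethoxy)-4-methylphenyl]methanol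
Conditions: LiAlH4, THF, 0 °C → rt; then H2O
Reagents that add atoms: none
Why: Hydride reduction of the lactone by LiAlH4 gives the diol, the ethers are inert and the existing stereocenter is not touched (racemic).

Step 6
Reactants: 10 racemic (2,6-dimethoxyphenyl)[2-(hydroxymethyl)-3-methoxy-6-(methoxymethoxy)-4-methylphenyl]methanol
Product: 11 2-(2,6-dimethoxybenzoyl)-6-methoxy-3-(methoxymethoxy)-5-methylbenzaldehyde
Conditions: (COCl)2, DMSO, CH2Cl2, −78 °C; then Et3N, −78 → 0 °C
Reagents that add atoms: none
Why: Swern oxidation activates both hydroxyl groups as alkoxysulfonium salts before the base is added, so the primary alcohol goes to the aldehyde and the secondary one to the diaryl ketone without a lactol that would be oxidized back to phthalide 8.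

Step 7
Reactants: 9 2-[(2,6-dimethoxyphenyl)methyl]-6-methoxy-3-(methoxymethoxy)-5-methylbenzoic acid; 11 2-(2,6-dimethoxybenzoyl)-6-methoxy-3-(methoxymethoxy)-5-methylbenzaldehyde
Product: 14 3-[2-(2,6-dimethoxybenzoyl)-3-hydroxy-6-methoxy-5-methylphenyl]-4-(2,6-dimethoxyphenyl)-5-hydroxy-8-methoxy-7-methyl-3,4-dihydro-1H-2-benzopyran-1-one (cis/trans mixture of racemates), via benzylic dianion 12 (not isolated), via hydroxy acid 13 (not isolated)
Conditions: 9, LiN(i-Pr)2 (2.2 equiv), THF, −78 → 0 °C; then 11, −78 °C → rt; then 3 M HCl, MeOH–THF, 50 °C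
Reagents that add atoms: none
Why: Lateral lithiation of a 2-benzylbenzoic acid and addition of the dianion to an aldehyde is the classical aldol-type entry to 3,4-disubstituted dihydroisocoumarins: the nucleophile should attack the aldehyde of 11 and not its doubly shielded diaryl ketone, and aqueous-methanolic HCl then closes the δ-lactone and cleaves both MOM ethers as dimethoxymethane; the two new stereocenters form unselectively, which does not matter because step 8 erases both.

Step 8
Reactants: 14 3-[2-(2,6-dimethoxybenzoyl)-3-hydroxy-6-methoxy-5-methylphenyl]-4-(2,6-dimethoxyphenyl)-5-hydroxy-8-methoxy-7-methyl-3,4-dihydro-1H-2-benzopyran-1-one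
Product: 15 acredinone A, 2-[2-(2,6-dimethoxybenzoyl)-3-hydroxy-6-methoxy-5-methylphenyl]-3-(2,6-dimethoxyphenyl)-4-hydroxy-7-methoxy-6-methyl-1H-inden-1-one
Conditions: P2O5–MeSO3H (1:10 w/w, as medium), 25 °C; then ice–H2O
Reagents that add atoms: none
Why: In the strongly acidic dehydrating medium the protonated δ-lactone of 14 should open at its benzylic alkyl–oxygen bond (E1) to the 2-(1,2-diarylvinyl)benzoic acid, whose 2,6-disubstituted carboxyl group ionizes readily to an aroyl cation that attacks the electron-rich trisubstituted alkene at C2, and loss of the C2 proton from the resulting C3 carbocation gives the indenone, so that the six-membered ring C1–O–C2–C3–C3a–C7a contracts to the five-membered ring C1–C2–C3–C3a–C7a with the ring oxygen leaving as water. The closest known reaction type is the acid-mediated rearrangement of γ- and δ-lactones to cyclopentenones in polyphosphoric acid or P2O5–MeSO3H (lactone to unsaturated acid to intramolecular acylation of the alkene). The only ring closed is the five-membered enone ring, formed by a cationic 5-endo acylation of the alkene that can equally be seen as a Nazarov-type 4π closure of the aroyl–styrene pentadienyl cation. No stereocenter is created and both stereocenters of 14 are erased, so the cis/trans mixture converges. The step needs C-acylation at C2 to win over return to a lactone and over attack on an aryl ring: the 2,6-dimethoxyphenyl group on C3 and ring A on C2 are substituted at every ortho position, which blocks closure onto either aryl ring, and relactonization (also to the five-membered phthalide) is reversible whereas the acylation is not.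

Compound list
1 | 4-methoxy-3-methylphenol | COc1ccc(O)cc1C | starting material
2 | 1-methoxy-4-(methoxymethoxy)-2-methylbenzene | COCOc1ccc(OC)c(C)c1 | intermediate
3 | 2,6-dimethoxybenzaldehyde | COc1cccc(OC)c1C=O | starting material
4 | [5-methoxy-2-(methoxymethoxy)-4-methylphenyl]lithium | COCOc1cc(C)c(OC)cc1[Li] | intermediate
5 | (2,6-dimethoxyphenyl)[5-methoxy-2-(methoxymethoxy)-4-methylphenyl]methanol, racemic | COCOc1cc(C)c(OC)cc1C(O)c1c(OC)cccc1OC | intermediate
6 | lithium (2,6-dimethoxyphenyl)[2-lithio-3-methoxy-6-(methoxymethoxy)-4-methylphenyl]methanolate, racemic | COCOc1cc(C)c(OC)c([Li])c1C(O[Li])c1c(OC)cccc1OC | intermediate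
7 | 2-[(2,6-dimethoxyphenyl)(hydroxy)methyl]-6-methoxy-3-(methoxymethoxy)-5-methylbenzoic acid, racemic | COCOc1cc(C)c(OC)c(C(=O)O)c1C(O)c1c(OC)cccc1OC | intermediate
8 | 3-(2,6-dimethoxyphenyl)-7-methoxy-4-(methoxymethoxy)-6-methyl-2-benzofuran-1(3H)-one, racemic | COCOc1cc(C)c(OC)c2C(=O)OC(c3c(OC)cccc3OC)c12 | intermediate
9 | 2-[(2,6-dimethoxyphenyl)methyl]-6-methoxy-3-(methoxymethoxy)-5-methylbenzoic acid | COCOc1cc(C)c(OC)c(C(=O)O)c1Cc1c(OC)cccc1OC | intermediate
10 | (2,6-dimethoxyphenyl)[2-(hydroxymethyl)-3-methoxy-6-(methoxymethoxy)-4-methylphenyl]methanol, racemic | COCOc1cc(C)c(OC)c(CO)c1C(O)c1c(OC)cccc1OC | intermediate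
11 | 2-(2,6-dimethoxybenzoyl)-6-methoxy-3-(methoxymethoxy)-5-methylbenzaldehyde | COCOc1cc(C)c(OC)c(C=O)c1C(=O)c1c(OC)cccc1OC | intermediate
12 | lithium 2-[(2,6-dimethoxyphenyl)(lithio)methyl]-6-methoxy-3-(methoxymethoxy)-5-methylbenzoate (benzylic dianion of 9) | COCOc1cc(C)c(OC)c(C(=O)O[Li])c1C([Li])c1c(OC)cccc1OC | intermediate
13 | 2-{2-[2-(2,6-dimethoxybenzoyl)-6-methoxy-3-(methoxymethoxy)-5-methylphenyl]-1-(2,6-dimethoxyphenyl)-2-hydroxyethyl}-6-methoxy-3-(methoxymethoxy)-5-methylbenzoic acid, mixture of diastereomers, each racemic | COCOc1cc(C)c(OC)c(C(=O)O)c1C(c2c(OC)cccc2OC)C(O)c3c(C(=O)c4c(OC)cccc4OC)c(OCOC)cc(C)c3OC | intermediate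
14 | 3-[2-(2,6-dimethoxybenzoyl)-3-hydroxy-6-methoxy-5-methylphenyl]-4-(2,6-dimethoxyphenyl)-5-hydroxy-8-methoxy-7-methyl-3,4-dihydro-1H-2-benzopyran-1-one, cis/trans mixture, each racemic | O=C1OC(c3c(C(=O)c4c(OC)cccc4OC)c(O)cc(C)c3OC)C(c5c(OC)cccc5OC)c2c(O)cc(C)c(OC)c12 | intermediate
15 | acredinone A, 2-[2-(2,6-dimethoxybenzoyl)-3-hydroxy-6-methoxy-5-methylphenyl]-3-(2,6-dimethoxyphenyl)-4-hydroxy-7-methoxy-6-methyl-1H-inden-1-one (no stereocenter) | COc1cccc(OC)c1C(=O)c1c(O)cc(C)c(OC)c1C1=C(c2c(OC)cccc2OC)c2c(O)cc(C)c(OC)c2C1=O | target

Total step count: 8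
Longest linear sequence: 7 steps (1 → 2 → 5 → 8 → 10 → 11 → 14 → 15; step 4 is the side branch from 8 to 9).

Steps most likely to fail

Step 8 (key step). The strong acid may strip the electron-rich 2,6-dimethoxyaryl groups (protodeacylation of the hindered diaryl ketone), cleave a methyl ether next to a carbonyl group, or let the free phenol rings be acylated intermolecularly before the ring contraction is complete. The fallback splits the contraction into a basic and a mildly acidic stage. Starting from 14, KOt-Bu in THF opens the lactone by β-elimination of the carboxylate (the C3–H is doubly benzylic) to the stilbene carboxylic acid F1 (E/Z mixture). Trifluoroacetic anhydride in CH2Cl2 at 0 °C then forms the mixed anhydride, which should acylate C2 intramolecularly while the phenols are masked in passing as the bis(trifluoroacetate) F2. K2CO3 in MeOH frees the phenols and returns to 15.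

Step 7. Addition of the hindered dianion 12 to the doubly ortho-substituted aldehyde may be slow or reversible, so that proton or electron transfer takes over from C–C bond formation. The fallback changes the nucleophile to the planar, ring-constrained enolate of the phthalide. Starting from 8 (LiN(SiMe3)2, THF, −78 °C) and 11, aldol addition at C3 of the phthalide should give adduct F3 (mixture of diastereomers). Hydrogenolysis of its benzylic lactone C–O bond (H2, Pd/C, as in step 4) then gives hydroxy acid 13, which is taken on to 14 with HCl in MeOH as in step 7.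

Step 3. The second lithiation may go to another position (next to the OMOM group, or on the dimethoxyphenyl ring) or stall at the mono-anion. The fallback introduces the carboxyl carbon before the aryl group. Starting from 2, lithiation as in step 2 and quench with N,N-dimethylformamide give aldehyde F4. The aldehyde is masked in the flask as its lithium α-amino alkoxide (with LiN(Me)CH2CH2NMe2), which directs n-BuLi to the only free ortho position, flanked by the methoxy group; carboxylation and acidification give the 3-hydroxyphthalide F5. Addition of 2,6-dimethoxyphenyllithium (2 equiv, from 1,3-dimethoxybenzene and n-BuLi) to its open aldehyde form and acidic lactonization return to 8.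

Further compounds
F1 | step 8 | 2-{1-(2,6-dimethoxyphenyl)-2-[2-(2,6-dimethoxybenzoyl)-3-hydroxy-6-methoxy-5-methylphenyl]ethenyl}-3-hydroxy-6-methoxy-5-methylbenzoic acid, E/Z mixture | OC(=O)c1c(OC)c(C)cc(O)c1C(c2c(OC)cccc2OC)=Cc3c(C(=O)c4c(OC)cccc4OC)c(O)cc(C)c3OC
F2 | step 8 | acredinone A bis(trifluoroacetate) | COc1cccc(OC)c1C(=O)c1c(OC(=O)C(F)(F)F)cc(C)c(OC)c1C1=C(c2c(OC)cccc2OC)c2c(OC(=O)C(F)(F)F)cc(C)c(OC)c2C1=O
F3 | step 7 | 3-{[2-(2,6-dimethoxybenzoyl)-6-methoxy-3-(methoxymethoxy)-5-methylphenyl](hydroxy)methyl}-3-(2,6-dimethoxyphenyl)-7-methoxy-4-(methoxymethoxy)-6-methyl-2-benzofuran-1(3H)-one, mixture of diastereomers, each racemic | COCOc1cc(C)c(OC)c2C(=O)OC(c3c(OC)cccc3OC)(C(O)c4c(C(=O)c5c(OC)cccc5OC)c(OCOC)cc(C)c4OC)c12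
F4 | step 3 | 5-methoxy-2-(methoxymethoxy)-4-methylbenzaldehyde | COCOc1cc(C)c(OC)cc1C=O
F5 | step 3 | 3-hydroxy-7-methoxy-4-(methoxymethoxy)-6-methyl-2-benzofuran-1(3H)-one, racemic | COCOc1cc(C)c(OC)c2C(=O)OC(O)c12
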